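3 questions stand on this flask: what has stopped it by the asked time, how much target it holds, and how much isomer of the product.

substrate 20 mM; coupling partner 22.0 mM; time 30 h

    2 coupling partner → homo dimer (k1 = 0.0286 M⁻¹ s⁻¹)
    substrate ⇌ other conformer (K2 = 4.13, k2 = 5.28 × 10⁻⁴ s⁻¹)
    coupling partner + other conformer → isomer of the product (k3 = 0.112 M⁻¹ s⁻¹)
    substrate + coupling partner → target (k4 = 0.0535 M⁻¹ s⁻¹)

* at 30 h, what has stopped the reaction, if anything has (other conformer counts as not reacted) (forward and back rates have come level / all of the substrate has reacted / the coupling partner has run out first / it is still moving)
* how much target there is at 30 h, in percent of the substrate charged
* how much isomer of the product there is at 30 h, in percent of the substrate charged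

- where a step has two of a species, its rate is k times that concentration squared, and two are used at each turn
- in a conversion other conformer counts as not yet reacted
- the reaction counts as stopped when no species that holds the substrate changes by six tenths of a point or more over the second half of the time
- run time (flask): 30 h

I read the clocks from the fastest up. At the charged coupling partner, substrate couples with a half-life of 0.164 h. Partner dimerises with a first half-life of 0.221 h, more slowly than that. Substrate and other conformer relax towards their balance with a half-life of 0.294 h, more slowly again. The run of 30 h is far longer than any of these. The first three rungs lie within a factor of 1.79, so none finishes before the next begins, and the question becomes how the partner divides.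

With the mixture at balance, substrate and conformer together couple with a mean constant of 0.101 M⁻¹ s⁻¹. Partner then goes to homo dimer at 0.625 per partner coupled: this ratio, twice the dimerisation constant times partner over the mean constant times substrate and conformer, at the charges, is the dimer claim. For pure substrate at the start the ratio stands higher, at 1.18. It then drifts down as conformer builds and partner, losing by both roads, falls against the substrate forms. I commit to the balanced value. Homo dimer then takes 38.5% of the partner, and coupling reaches 67.7% of the substrate, less than the whole, so I expect the partner, the limiting reagent, to give out first. My reckoning stops at that sum.

The forecast gives the coupling partner has run out first, with target 41% and isomer 29.5%, a sum of 70.5%, above mine. Its ground: “target forms first while the faster-reacting conformer builds up and then takes most of the late coupling partner”.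

The simulation gives the coupling partner has run out first, with 0% of the partner left at 30.0 h, target 43.0% and isomer 25.9%. To part the flask from the forecast a charge has to move: target has shifted 5 points with the partner charge moved alone to 18.2 mM or 26.5 mM, and with the substrate charge moved alone to 14.0 mM or 27.1 mM. In this flask the 4.11 mM of homo dimer at 30.0 h holds 37.4% of the partner, against 38.5% from the dimer claim of 0.625. The neighbour charged with 13 mM has a claim of 0.370, which reckons coupling at 47.5% of the substrate, and that flask holds 48.9% as target and isomer together.

All constants belong to no real substance; the run is a simulation.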